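## Retrosynthetic overview

1. Target 30 comes from lactone 27 by PMB removal, isobutyrylation and desilylation. Locants follow cyclodeca[b]furan numbering: O1, C2 (carbonyl), C3 (methylidene carbon), C3a, C4 (ester carbinol), C6=C7, C10, C11a.
2. Lactone 27 comes from the acyclic allenyl aldehyde 24 and CO2 in one operation. Zerovalent nickel carboxylates the central allene carbon (C2–C3 bond), the resulting 2-carboxyallylnickel adds to the aldehyde (C3a–C11a bond, ten-membered carbocycle), and acid then closes O1–C2 (five-membered lactone).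
3. Enabling feature: the α-methylene-γ-butyrolactone is a 2-carboxyallyl unit on a carbinol carbon. The exocyclic CH2, C3 and C3a are the three carbons of a terminal allene, C2 is one carbon at the oxidation level of CO2, C11a–O1 is a former aldehyde, and the ring-cis C6=C7 alkene pre-folds the chain.
4. Aldehyde 24 comes from aldol condensation of West lactone 5 (carries C4) with East aldehyde 16 (carries C10), which sets the C6=C7 geometry. One LiAlH4 operation then opens the lactone to the C6 hydroxymethyl group and converts the propargylic methyl ether into the allene.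
5. Lactone 5 comes from asymmetric transfer hydrogenation of ynone 3, and aldehyde 16 from an Evans allylation. Ring order: carbocycle, then lactone, both in step 16.

Key step: step 16

Remark on the chemistry: metal salts of numbered compounds (enolates, alkoxides, carboxylates) and species inside catalytic cycles are treated as reactive forms and carry no number; covalent intermediates that accumulate between two operations of a step are numbered.

## Route

Step 1
Reactants: 1 methyl 4-chloro-4-oxobutanoate; 2 3-methoxyprop-1-yne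
Product: 3 methyl 7-methoxy-4-oxohept-5-ynoate
Conditions: PdCl2(PPh3)2 (2 mol %), CuI (4 mol %), Et3N, THF, rt
Reagents that add atoms: none
Why: Acyl Sonogashira coupling of an acid chloride with a terminal alkyne should give the ynone directly, the methyl ester being inert under these conditions.

Step 2
Reactants: 3 methyl 7-methoxy-4-oxohept-5-ynoate
Product: 5 (5R)-5-(3-methoxyprop-1-yn-1-yl)oxolan-2-one, via hydroxy ester 4 (not isolated)
Conditions: RuCl[(R,R)-TsDPEN](p-cymene) (1 mol %), i-PrOH, rt; then TsOH·H2O (cat.), CH2Cl2, rt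
Reagents that add atoms: none
Why: Noyori asymmetric transfer hydrogenation of an alkynyl ketone with the (R,R) catalyst should deliver hydride to the face that gives the (R)-propargylic alcohol (the alkyne acts as the π-recognition group), and acid-catalysed lactonization then closes the γ-lactone without touching the new stereocenter (the future C4).

Step 3
Reactants: 6 methyl 4,4-dimethoxybutanoate
Product: 7 4,4-dimethoxybutanoic acid
Conditions: LiOH·H2O, THF/H2O, 0 °C → rt; cold 1 M HCl to pH 4
Reagents that add atoms: lithium hydroxide, [Li+].[OH-]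
Why: Ester saponification, with the dimethyl acetal stable to base and to the brief cold acidification.

Step 4
Reactants: 7 4,4-dimethoxybutanoic acid; 8 (4R)-4-benzyl-1,3-oxazolidin-2-one
Product: 10 (4R)-4-benzyl-3-(4,4-dimethoxybutanoyl)-1,3-oxazolidin-2-one, via mixed anhydride 9 (not isolated)
Conditions: t-BuCOCl, Et3N, THF, −20 °C; then LiCl, 8, −20 °C → rt
Reagents that add atoms: none
Why: N-Acylation of the Evans auxiliary through the pivaloyl mixed anhydride, the hindered pivaloyl carbonyl directing attack to the desired acyl group.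

Step 5
Reactants: 10 (4R)-4-benzyl-3-(4,4-dimethoxybutanoyl)-1,3-oxazolidin-2-one
Product: 11 (4R)-4-benzyl-3-[(2R)-2-(2,2-dimethoxyethyl)pent-4-enoyl]-1,3-oxazolidin-2-one
Conditions: NaN(SiMe3)2, THF, −78 °C; allyl iodide, −78 → −45 °C
Reagents that add atoms: allyl iodide, C=CCI
Why: Evans asymmetric alkylation, in which allyl iodide should approach the chelated sodium Z-enolate on the face opposite the benzyl group and so set the (R) centre that becomes C10.

Step 6
Reactants: 11 (4R)-4-benzyl-3-[(2R)-2-(2,2-dimethoxyethyl)pent-4-enoyl]-1,3-oxazolidin-2-one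
Product: 12 (2R)-2-(2,2-dimethoxyethyl)pent-4-en-1-ol
Conditions: LiBH4, MeOH (1 equiv), Et2O, 0 °C
Reagents that add atoms: none
Why: Reductive cleavage of the N-acyl oxazolidinone by borohydride should give the primary alcohol and return the auxiliary, with acetal and alkene untouched and the stereocenter no longer enolizable.

Step 7
Reactants: 12 (2R)-2-(2,2-dimethoxyethyl)pent-4-en-1-ol
Product: 13 tert-butyl{[(2R)-2-(2,2-dimethoxyethyl)pent-4-en-1-yl]oxy}diphenylsilane
Conditions: TBDPSCl, imidazole, CH2Cl2, rt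
Reagents that add atoms: tert-butyl(chloro)diphenylsilane, CC(C)(C)[Si](Cl)(c1ccccc1)c1ccccc1
Why: Silylation of a primary alcohol with an acid-robust silyl group that must later survive acetal hydrolysis.

Step 8
Reactants: 13 tert-butyl{[(2R)-2-(2,2-dimethoxyethyl)pent-4-en-1-yl]oxy}diphenylsilane
Product: 15 (4R)-4-({[tert-butyl(diphenyl)silyl]oxy}methyl)-6,6-dimethoxyhexan-1-ol, via B-alkyl-9-BBN 14 (not isolated)
Conditions: 9-BBN, THF, 0 °C → rt; then NaOH, H2O2, 0 °C
Reagents that add atoms: hydrogen peroxide, OO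
Why: Anti-Markovnikov hydroboration–oxidation of the terminal alkene should give the three-carbon arm that ends in a primary alcohol.

Step 9
Reactants: 15 (4R)-4-({[tert-butyl(diphenyl)silyl]oxy}methyl)-6,6-dimethoxyhexan-1-ol
Product: 16 (4R)-4-({[tert-butyl(diphenyl)silyl]oxy}methyl)-6,6-dimethoxyhexanal
Conditions: Dess–Martin periodinane, NaHCO3, CH2Cl2, 0 °C → rt
Reagents that add atoms: none
Why: Buffered Dess–Martin oxidation of a primary alcohol to the aldehyde, mild enough for the acetal and the silyl ether.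

Step 10
Reactants: 5 (5R)-5-(3-methoxyprop-1-yn-1-yl)oxolan-2-one; 16 (4R)-4-({[tert-butyl(diphenyl)silyl]oxy}methyl)-6,6-dimethoxyhexanal
Product: 17 (5R)-3-[(4R)-4-({[tert-butyl(diphenyl)silyl]oxy}methyl)-1-hydroxy-6,6-dimethoxyhexyl]-5-(3-methoxyprop-1-yn-1-yl)oxolan-2-one (both new centres as mixtures)
Conditions: LiN(i-Pr)2, THF, −78 °C; then 16, −78 °C; aq. NH4Cl
Reagents that add atoms: none
Why: Aldol addition of the lithium lactone enolate to the aldehyde joins the two fragments, and the configuration of the two new centres is irrelevant because both are destroyed in step 11.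

Step 11
Reactants: 17 β-hydroxy lactone (aldol adduct)
Product: 19 (3E,5R)-3-[(4R)-4-({[tert-butyl(diphenyl)silyl]oxy}methyl)-6,6-dimethoxyhexylidene]-5-(3-methoxyprop-1-yn-1-yl)oxolan-2-one, via mesylate 18 (not isolated)
Conditions: MsCl, Et3N, CH2Cl2, 0 °C; then DBU, 0 °C → rt
Reagents that add atoms: none
Why: Mesylation and E1cB elimination should give the thermodynamically preferred E-alkylidene lactone (chain anti to the lactone carbonyl), which is exactly the ring-cis C6=C7 geometry of the target.

Step 12
Reactants: 19 (3E,5R)-alkylidene lactone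
Product: 21 (2E,6R)-6-({[tert-butyl(diphenyl)silyl]oxy}methyl)-2-[(2R)-2-hydroxypenta-3,4-dien-1-yl]-8,8-dimethoxyoct-2-en-1-ol, via propargylic diol 20 (not isolated)
Conditions: LiAlH4 (4 equiv), THF, 0 °C, then 60 °C; aq. KNaC4H4O6 work-up
Reagents that add atoms: none
Why: Hydride 1,2-reduction of the trisubstituted enoate lactone gives the diol, and the propargylic alkoxyaluminate then delivers hydride to the proximal alkyne carbon and expels methoxide (hydroxyl-directed trans-hydroalumination/elimination, overall SN2′), which should give the terminal allene with the carbinol stereocenter and the alkene geometry untouched.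

Step 13
Reactants: 21 allenyl diol
Product: 22 (4R,6E,10R)-6,10-bis({[tert-butyl(diphenyl)silyl]oxy}methyl)-12,12-dimethoxydodeca-1,2,6-trien-4-ol
Conditions: TBDPSCl (1.05 equiv), imidazole, CH2Cl2, −20 → 0 °C
Reagents that add atoms: tert-butyl(chloro)diphenylsilane, CC(C)(C)[Si](Cl)(c1ccccc1)c1ccccc1
Why: Chemoselective silylation, the bulky silyl chloride reacting with the primary allylic hydroxyl far faster than with the secondary allenylic one.

Step 14
Reactants: 22 (4R,6E,10R)-allenyl alcohol
Product: 23 4-methoxybenzyl ether of 22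
Conditions: NaH, 4-methoxybenzyl chloride, Bu4NI (cat.), THF/DMF, 0 °C → rt
Reagents that add atoms: 4-methoxybenzyl chloride, COc1ccc(CCl)cc1
Why: Williamson etherification installs an oxidatively removable, non-leaving ether at the allenylic position, where an ester would risk ionization or β-elimination in step 16.

Step 15
Reactants: 23 PMB ether dimethyl acetal
Product: 24 (3R,6E,9R)-3,7-bis({[tert-butyl(diphenyl)silyl]oxy}methyl)-9-[(4-methoxyphenyl)methoxy]dodeca-6,10,11-trienal
Conditions: PPTS (0.2 equiv), acetone/H2O 10:1, 45 °C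
Reagents that add atoms: water, O
Why: Mild acid-catalysed acetal hydrolysis should free the aldehyde while the TBDPS ethers, the PMB ether and the allene survive.

Step 16
Reactants: 24 (3R,6E,9R)-allenyl aldehyde
Product: 27 (3aR,4R,6E,10R,11aR)-6,10-bis({[tert-butyl(diphenyl)silyl]oxy}methyl)-4-[(4-methoxyphenyl)methoxy]-3-methylidene-3a,4,5,8,9,10,11,11a-octahydrocyclodeca[b]furan-2(3H)-one, via oxanickelacycle 25 (not isolated), via seco hydroxy acid 26 (not isolated)
Conditions: Ni(cod)2 (1.2 equiv), DBU (2.5 equiv), CO2 (1 atm), THF, 0 °C, slow addition of 24 (final 2 mM), then rt; 1 M HCl; TsOH·H2O (cat.), CH2Cl2, rt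
Reagents that add atoms: carbon dioxide, O=C=O
Why: Proposed new method: zerovalent nickel with DBU and CO2 should couple the terminal allene by oxidative cyclization at its central carbon (C2–C3 bond) to the 2-carboxylato-allylnickel 25, whose substituted allyl terminus then adds to the tethered aldehyde through a six-membered nickel-bound allyl-transfer transition state (C3a–C11a bond), and acid converts the resulting γ-hydroxy acid 26 into the lactone; the closest known reaction type is the nickel-mediated sequential coupling of terminal allenes, CO2 and aryl aldehydes, here made intramolecular with an aliphatic aldehyde, and the ring-closing half mirrors the allylchromium (CrCl2) and allylnickel closures of 2-(alkoxycarbonyl)allyl halides onto aldehydes that are established for ten-membered germacranolide rings. The carbocycle closes as a ten-membered ring by intramolecular carbonyl allylation (the cis C6=C7 alkene folds the chain and slow addition keeps 24 dilute), and the five-membered lactone closes by 5-exo-trig attack of the C11a hydroxyl on the carboxylic acid. The C3a configuration is controlled by the C4 stereocenter: 1,3-allylic strain holds the C4–H bond in the allyl plane, the ring chain (C5) lies anti to the incoming aldehyde, and bonding should therefore occur on the face that carries the PMB-ether oxygen, which can also bind nickel. The C11a configuration is controlled by the chair-like transfer state in which both ring branches (C4 on C3a, C11 on C11a) are equatorial, reached from the E-configured σ-allyl form by π–σ–π isomerization, which should give the anti adduct and hence the trans-fused lactone. The step needs carboxylation of the allene before the aldehyde is engaged, branched (γ) attack of the allyl unit and no β-elimination at C4; the large excess of CO2 and the eight-atom separation of allene and aldehyde secure the first, nickel on the CH2 terminus of the chelated nickelalactone secures the second, and the PMB ether in place of the final ester at C4 secures the third.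

Step 17
Reactants: 27 PMB-protected lactone
Product: 28 (3aR,4R,6E,10R,11aR)-6,10-bis({[tert-butyl(diphenyl)silyl]oxy}methyl)-4-hydroxy-3-methylidene-3a,4,5,8,9,10,11,11a-octahydrocyclodeca[b]furan-2(3H)-one
Conditions: DDQ (1.3 equiv), CH2Cl2/pH 7 buffer 10:1, 0 °C
Reagents that add atoms: none
Why: Oxidative cleavage of the PMB ether by DDQ under neutral conditions should leave the α-methylene lactone, the silyl ethers and the trisubstituted alkene untouched.

Step 18
Reactants: 28 C4 alcohol
Product: 29 (3aS,4R,6E,10R,11aR)-6,10-bis({[tert-butyl(diphenyl)silyl]oxy}methyl)-3-methylidene-2-oxo-2,3,3a,4,5,8,9,10,11,11a-decahydrocyclodeca[b]furan-4-yl 2-methylpropanoate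
Conditions: (i-PrCO)2O (3 equiv), Et3N, DMAP (0.2 equiv), CH2Cl2, 0 °C → rt
Reagents that add atoms: 2-methylpropanoic anhydride, CC(C)C(=O)OC(=O)C(C)C
Why: DMAP-catalysed acylation of the only free hydroxyl with retention at C4 (the C3a descriptor changes from R to S only because the CIP priorities change).

Step 19
Reactants: 29 bis-silyl isobutyrate
Product: 30 (3aS,4R,6E,10R,11aR)-6,10-bis(hydroxymethyl)-3-methylidene-2-oxo-2,3,3a,4,5,8,9,10,11,11a-decahydrocyclodeca[b]furan-4-yl 2-methylpropanoate (target)
Conditions: HF·pyridine, pyridine, THF, 0 °C → rt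
Reagents that add atoms: none
Why: Fluoride-mediated desilylation under buffered acidic conditions should free both primary alcohols without acyl migration or conjugate addition to the α-methylene lactone.

## Compound list

1 | methyl 4-chloro-4-oxobutanoate | COC(=O)CCC(Cl)=O | starting material
2 | 3-methoxyprop-1-yne | COCC#C | starting material
3 | methyl 7-methoxy-4-oxohept-5-ynoate | COCC#CC(=O)CCC(=O)OC | intermediate
4 | methyl (4R)-4-hydroxy-7-methoxyhept-5-ynoate (formed in the flask) | COCC#C[C@H](O)CCC(=O)OC | intermediate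
5 | (5R)-5-(3-methoxyprop-1-yn-1-yl)oxolan-2-one | COCC#C[C@H]1CCC(=O)O1 | intermediate
6 | methyl 4,4-dimethoxybutanoate | COC(=O)CCC(OC)OC | starting material
7 | 4,4-dimethoxybutanoic acid | OC(=O)CCC(OC)OC | intermediate
8 | (4R)-4-benzyl-1,3-oxazolidin-2-one | O=C1N[C@H](Cc2ccccc2)CO1 | starting material
9 | 4,4-dimethoxybutanoic 2,2-dimethylpropanoic anhydride (formed in the flask) | COC(OC)CCC(=O)OC(=O)C(C)(C)C | intermediate
10 | (4R)-4-benzyl-3-(4,4-dimethoxybutanoyl)-1,3-oxazolidin-2-one | COC(OC)CCC(=O)N1[C@H](Cc2ccccc2)COC1=O | intermediate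
11 | (4R)-4-benzyl-3-[(2R)-2-(2,2-dimethoxyethyl)pent-4-enoyl]-1,3-oxazolidin-2-one | C=CC[C@H](CC(OC)OC)C(=O)N1[C@H](Cc2ccccc2)COC1=O | intermediate
12 | (2R)-2-(2,2-dimethoxyethyl)pent-4-en-1-ol | C=CC[C@H](CC(OC)OC)CO | intermediate
13 | tert-butyl{[(2R)-2-(2,2-dimethoxyethyl)pent-4-en-1-yl]oxy}diphenylsilane | C=CC[C@H](CC(OC)OC)CO[Si](c1ccccc1)(c1ccccc1)C(C)(C)C | intermediate
14 | 9-[(4R)-4-({[tert-butyl(diphenyl)silyl]oxy}methyl)-6,6-dimethoxyhexyl]-9-borabicyclo[3.3.1]nonane (formed in the flask) | C(CC[C@H](CC(OC)OC)CO[Si](c1ccccc1)(c1ccccc1)C(C)(C)C)B1C2CCCC1CCC2 | intermediate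
15 | (4R)-4-({[tert-butyl(diphenyl)silyl]oxy}methyl)-6,6-dimethoxyhexan-1-ol | OCCC[C@H](CC(OC)OC)CO[Si](c1ccccc1)(c1ccccc1)C(C)(C)C | intermediate
16 | (4R)-4-({[tert-butyl(diphenyl)silyl]oxy}methyl)-6,6-dimethoxyhexanal | O=CCC[C@H](CC(OC)OC)CO[Si](c1ccccc1)(c1ccccc1)C(C)(C)C | intermediate
17 | (5R)-3-[(4R)-4-({[tert-butyl(diphenyl)silyl]oxy}methyl)-1-hydroxy-6,6-dimethoxyhexyl]-5-(3-methoxyprop-1-yn-1-yl)oxolan-2-one, mixture at the two new centres | COCC#C[C@H]1CC(C(O)CC[C@H](CC(OC)OC)CO[Si](c2ccccc2)(c2ccccc2)C(C)(C)C)C(=O)O1 | intermediate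
18 | methanesulfonate of 17 (formed in the flask) | COCC#C[C@H]1CC(C(OS(C)(=O)=O)CC[C@H](CC(OC)OC)CO[Si](c2ccccc2)(c2ccccc2)C(C)(C)C)C(=O)O1 | intermediate
19 | (3E,5R)-3-[(4R)-4-({[tert-butyl(diphenyl)silyl]oxy}methyl)-6,6-dimethoxyhexylidene]-5-(3-methoxyprop-1-yn-1-yl)oxolan-2-one | COCC#C[C@H]1C/C(=C\CC[C@H](CC(OC)OC)CO[Si](c2ccccc2)(c2ccccc2)C(C)(C)C)C(=O)O1 | intermediate
20 | (2E,6R)-6-({[tert-butyl(diphenyl)silyl]oxy}methyl)-2-[(2R)-2-hydroxy-5-methoxypent-3-yn-1-yl]-8,8-dimethoxyoct-2-en-1-ol (formed in the flask) | COCC#C[C@H](O)C/C(CO)=C\CC[C@H](CC(OC)OC)CO[Si](c1ccccc1)(c1ccccc1)C(C)(C)C | intermediate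
21 | (2E,6R)-6-({[tert-butyl(diphenyl)silyl]oxy}methyl)-2-[(2R)-2-hydroxypenta-3,4-dien-1-yl]-8,8-dimethoxyoct-2-en-1-ol | C=C=C[C@H](O)C/C(CO)=C\CC[C@H](CC(OC)OC)CO[Si](c1ccccc1)(c1ccccc1)C(C)(C)C | intermediate
22 | (4R,6E,10R)-6,10-bis({[tert-butyl(diphenyl)silyl]oxy}methyl)-12,12-dimethoxydodeca-1,2,6-trien-4-ol | C=C=C[C@H](O)C/C(CO[Si](c1ccccc1)(c1ccccc1)C(C)(C)C)=C\CC[C@H](CC(OC)OC)CO[Si](c1ccccc1)(c1ccccc1)C(C)(C)C | intermediate
23 | 4-methoxybenzyl ether of 22 (4R,6E,10R) | C=C=C[C@H](OCc1ccc(OC)cc1)C/C(CO[Si](c1ccccc1)(c1ccccc1)C(C)(C)C)=C\CC[C@H](CC(OC)OC)CO[Si](c1ccccc1)(c1ccccc1)C(C)(C)C | intermediate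
24 | (3R,6E,9R)-3,7-bis({[tert-butyl(diphenyl)silyl]oxy}methyl)-9-[(4-methoxyphenyl)methoxy]dodeca-6,10,11-trienal | C=C=C[C@H](OCc1ccc(OC)cc1)C/C(CO[Si](c1ccccc1)(c1ccccc1)C(C)(C)C)=C\CC[C@H](CC=O)CO[Si](c1ccccc1)(c1ccccc1)C(C)(C)C | intermediate
25 | oxanickelacycle from the allene of 24 and CO2 (divalent nickel, five-membered Ni–CH2–C(=CH–R)–C(=O)–O ring; DBU ligands not drawn, allyl geometry fluxional; formed in the flask) | O=C2O[Ni]CC2=C[C@H](OCc1ccc(OC)cc1)C/C(CO[Si](c1ccccc1)(c1ccccc1)C(C)(C)C)=C\CC[C@H](CC=O)CO[Si](c1ccccc1)(c1ccccc1)C(C)(C)C | intermediate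
26 | seco hydroxy acid of 27 (free C11a hydroxyl and free acrylic acid, same configuration at all four centres; formed in the flask) | C=C(C(=O)O)[C@@H]1[C@H](OCc2ccc(OC)cc2)C/C(CO[Si](c2ccccc2)(c2ccccc2)C(C)(C)C)=C\CC[C@@H](CO[Si](c2ccccc2)(c2ccccc2)C(C)(C)C)C[C@H]1O | intermediate
27 | (3aR,4R,6E,10R,11aR)-6,10-bis({[tert-butyl(diphenyl)silyl]oxy}methyl)-4-[(4-methoxyphenyl)methoxy]-3-methylidene-3a,4,5,8,9,10,11,11a-octahydrocyclodeca[b]furan-2(3H)-one | C=C1C(=O)O[C@@H]2C[C@H](CO[Si](c3ccccc3)(c3ccccc3)C(C)(C)C)CC/C=C(/CO[Si](c3ccccc3)(c3ccccc3)C(C)(C)C)C[C@@H](OCc3ccc(OC)cc3)[C@@H]12 | intermediate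
28 | (3aR,4R,6E,10R,11aR)-6,10-bis({[tert-butyl(diphenyl)silyl]oxy}methyl)-4-hydroxy-3-methylidene-3a,4,5,8,9,10,11,11a-octahydrocyclodeca[b]furan-2(3H)-one | C=C1C(=O)O[C@@H]2C[C@H](CO[Si](c3ccccc3)(c3ccccc3)C(C)(C)C)CC/C=C(/CO[Si](c3ccccc3)(c3ccccc3)C(C)(C)C)C[C@@H](O)[C@@H]12 | intermediate
29 | (3aS,4R,6E,10R,11aR)-6,10-bis({[tert-butyl(diphenyl)silyl]oxy}methyl)-3-methylidene-2-oxo-2,3,3a,4,5,8,9,10,11,11a-decahydrocyclodeca[b]furan-4-yl 2-methylpropanoate | C=C1C(=O)O[C@@H]2C[C@H](CO[Si](c3ccccc3)(c3ccccc3)C(C)(C)C)CC/C=C(/CO[Si](c3ccccc3)(c3ccccc3)C(C)(C)C)C[C@@H](OC(=O)C(C)C)[C@@H]12 | intermediate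
30 | (3aS,4R,6E,10R,11aR)-6,10-bis(hydroxymethyl)-3-methylidene-2-oxo-2,3,3a,4,5,8,9,10,11,11a-decahydrocyclodeca[b]furan-4-yl 2-methylpropanoate | C=C1C(=O)O[C@@H]2C[C@H](CO)CC/C=C(/CO)C[C@@H](OC(=O)C(C)C)[C@@H]12 | target

## Step count and risks

Total steps: 19. Longest linear sequence: 17 (steps 3–9, then steps 10–19); the West branch contributes steps 1–2.

Steps most likely to fail:

1. Step 16 (proposed new method). The aldehyde may be consumed by amidine- or nickel-promoted self-condensation or intermolecular coupling before the allylnickel closes the ring. The ring may also close with cis fusion or on the wrong face at C3a. Fallback with known chemistry, setting out from 23 and coming back at 27: copper-catalysed silacarboxylation of the allene (CuCl/PCy3, PhMe2Si–B(pin), CO2, the ligand that steers to the allylsilane regioisomer) would give the 2-(silylmethyl)alkenoic acid F1. TMSCHN2 would give the methyl ester F2, and PPTS in aqueous acetone the aldehyde F3. A Lewis-acid-promoted intramolecular Hosomi–Sakurai addition of the 2-(methoxycarbonyl)allylsilane to the aldehyde (BF3·OEt2, CH2Cl2, −78 °C, high dilution) would close the ten-membered ring to the hydroxy ester F4, which TsOH would lactonize to 27. This separates the C2–C3 bond formation from the ring closure and replaces the nickel-bound transition state by an open one.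

2. Step 12. Conjugate reduction of the enoate, incomplete elimination of methoxide, or over-reduction of the allenol may occur under the forcing hydride conditions. Fallback, setting out from 19 and coming back at 22: i-Bu2AlH at −78 °C would reduce only the lactone, so that diol 20 is isolated. Its primary hydroxyl would be silylated first (TBDPSCl, imidazole) to the mono-silylated propargylic alcohol F5. The hydroxyl-directed SN2′ hydride delivery would then be run on this single alkoxide with NaAlH2(OCH2CH2OMe)2 in THF, giving 22 directly. Lactone reduction and allene formation are thus decoupled and the order of protection and allene formation is reversed.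

3. Step 11. The alkene geometry may erode, or the exocyclic double bond may migrate into the lactone ring during the base-mediated elimination. Fallback, setting out from 5 (with 16) and coming back at 19: α-bromination of 5 (LiN(SiMe3)2, TMSCl, then NBS) would give the α-bromo lactone F6. PPh3 would give the phosphonium bromide F7, and aqueous NaOH the stabilized phosphorane F8. Wittig olefination of 16 with F8 in toluene should give 19 with the E geometry typical of lactone-derived stabilized ylides, with no aldol or elimination step.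

Further compounds
F1 | step 16 | (Z)-2-{[dimethyl(phenyl)silyl]methyl}alk-2-enoic acid from silacarboxylation of the allene of 23 | C[Si](C)(c1ccccc1)C/C(C(=O)O)=C\[C@H](OCc1ccc(OC)cc1)C/C(CO[Si](c1ccccc1)(c1ccccc1)C(C)(C)C)=C\CC[C@H](CC(OC)OC)CO[Si](c1ccccc1)(c1ccccc1)C(C)(C)C
F2 | step 16 | methyl ester of F1 | C[Si](C)(c1ccccc1)C/C(C(=O)OC)=C\[C@H](OCc1ccc(OC)cc1)C/C(CO[Si](c1ccccc1)(c1ccccc1)C(C)(C)C)=C\CC[C@H](CC(OC)OC)CO[Si](c1ccccc1)(c1ccccc1)C(C)(C)C
F3 | step 16 | aldehyde from acetal hydrolysis of F2 | C[Si](C)(c1ccccc1)C/C(C(=O)OC)=C\[C@H](OCc1ccc(OC)cc1)C/C(CO[Si](c1ccccc1)(c1ccccc1)C(C)(C)C)=C\CC[C@H](CC=O)CO[Si](c1ccccc1)(c1ccccc1)C(C)(C)C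
F4 | step 16 | methyl ester of seco hydroxy acid 26 | C=C(C(=O)OC)[C@@H]1[C@H](OCc2ccc(OC)cc2)C/C(CO[Si](c2ccccc2)(c2ccccc2)C(C)(C)C)=C\CC[C@@H](CO[Si](c2ccccc2)(c2ccccc2)C(C)(C)C)C[C@H]1O
F5 | step 12 | mono-silylated propargylic alcohol: primary TBDPS ether of diol 20 | COCC#C[C@H](O)C/C(CO[Si](c1ccccc1)(c1ccccc1)C(C)(C)C)=C\CC[C@H](CC(OC)OC)CO[Si](c1ccccc1)(c1ccccc1)C(C)(C)C
F6 | step 11 | (5R)-3-bromo-5-(3-methoxyprop-1-yn-1-yl)oxolan-2-one, mixture at C3 | COCC#C[C@H]1CC(Br)C(=O)O1
F7 | step 11 | [(5R)-5-(3-methoxyprop-1-yn-1-yl)-2-oxooxolan-3-yl]triphenylphosphonium bromide | COCC#C[C@H]1CC([P+](c2ccccc2)(c2ccccc2)c2ccccc2)C(=O)O1.[Br-]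
F8 | step 11 | (5R)-5-(3-methoxyprop-1-yn-1-yl)-3-(triphenyl-λ5-phosphanylidene)oxolan-2-one | COCC#C[C@H]1CC(=P(c2ccccc2)(c2ccccc2)c2ccccc2)C(=O)O1
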